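I decide to follow the electrophile as a fraction of its charge and leave the target aside, since the question is how much electrophile has reacted.

the same everywhere: electrophile 0.11 M

|  | nucleophile | solid base | remark | time |
|---|---|---|---|---|
| teal | 2.1 equiv | 1.2 equiv | run made earlier |  |
| ochre | 4.4 equiv | 1.2 equiv | run made earlier |  |
| green | 6.5 equiv | 1.2 equiv | run made earlier |  |
| Sunday's | 3.00 equiv | 1.20 equiv |  | 20 h |
| Tuesday's | 4.50 equiv | 1.20 equiv |  | 20 h |
| Friday's | 6.80 equiv | 1.20 equiv |  | 20 h |

- teal (time / h: electrophile / %, target / %): 1.33: 83, 15; 4.00: 69, 31; 6.00: 60, 33; 10.0: 50, 33; 15.0: 44, 33
- ochre (time / h: electrophile / %, target / %): 3.00: 54, 46; 6.00: 41, 50; 8.00: 32, 46; 12.0: 26, 49; 15.0: 24, 44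
- green (time / h: electrophile / %, target / %): 1.00: 69, 29; 2.00: 51, 43; 4.00: 38, 53; 8.00: 22, 54; 15.0: 15, 48

(scatter of a reading: 1.5 percentage points)

- part of the electrophile that has reacted at the end, Sunday's
- part of the electrophile that has reacted at the end, Tuesday's
- part of the electrophile that has reacted at the end, Friday's
- what raising the equivalents of nucleophile from its lowest to its highest value here does to the part of the electrophile that has reacted (changes below 5 percentage points count as none) (it rises / no change / it falls)

- solid base is a solid; its amount is given per volume of the solution
- what was read earlier has a scatter of 1.5 percentage points, one standard deviation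
- at the start none of the solid base is in solution

On a logarithmic plot the electrophile falls steeply and then flattens, so I read two times. The first is its opening pseudo-first-order lifetime: 7.14 h in the teal run, 2.69 h in the green run. The second is the life of whatever drives that fall, taking the slope to decay exponentially from the opening to the last two readings: 6.96 h in teal, 5.75 h in green. The ochre run's first reading, at 3.00 h, comes too late to give an opening. More nucleophile shortens the first time by more than the second.

The second time over the first is the reach, and the fraction left at a given time is e to the minus the part of the reach used by then; I use this only up to 20 h, not as a level at which the electrophile stops. It reads 0.975 in teal and 2.13 in green, so it grows as the 0.693 power of the equivalents. Taking the green life, a fraction 0.969 of the reach is used by 20 h. I therefore reckon 70.2%, 79.8% and 88.1% reacted.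

The forecast gives 68%, 79% and 88%, and says it rises; of the slowing it writes “which suggests the base or active nucleophile is running out”.

The flask gives 72.0%, 82.4% and 89.8%, and from the lowest to the highest nucleophile charge it rises, by 18 percentage points.

    electrophile + nucleophile → acid set free + target (k = 0.662 L mol⁻¹ h⁻¹)
    nucleophile + acid set free ⇌ protonated nucleophile, settled at all times (K = 1600 L mol⁻¹)
    acid set free + free base ⇌ salt of the base, settled at all times (K = 982 L mol⁻¹)
    solid base ⇌ free base, rate k4*(cs4 - [free base]) while solid is left; crystals form when [free base] > cs4 (solubility = 5.70 mM, k = 0.0164 h⁻¹)
    target ⇌ isomer of the product (K = 2.90, k = 0.0655 h⁻¹)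
    2 nucleophile → self-condensation product (k = 0.254 L mol⁻¹ h⁻¹)

Just after the start of Tuesday's flask, self-condensation uses nucleophile 3.5 times as fast as the coupling to target, and at 20 h unbound nucleophile stands at 10% of its charge and electrophile at 18%, a realised reach of 1.74 against my 1.60. With 11.0 equiv of nucleophile the reach scaled from teal leaves 5.10% of the electrophile by 20 h, and that neighbour flask holds 5.2%.

All runs were generated by integration on assumed constants; scatter was added.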